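**Retrosynthetic overview**

1. Target 16 ⇐ protected dimer 15 by global BBr3 deprotection; 15 ⇐ phenacyl ether 13 + 2-oxobutanoic acid 8, cutting C1–C8a and C2=C3 of the ethyl-naphthoquinone ring (one-pot acid-mediated aldol condensation / Friedel–Crafts cycloacylation).
2. Enabling feature: in the 3-alkoxy-2-ethyl-1,4-naphthoquinone ring, C3 is the methylene of an α-alkoxy aryl ketone (C4=O) and C1–C2 is an α-keto acid unit at the same overall oxidation level; C8a–H lies ortho to the C4 acyl group, para to the C6 oxygen and ortho to the C8 oxygen.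
3. 13 ⇐ tertiary alcohol (S)-12 + diazoketone 6 (Rh-carbenoid O–H insertion); (S)-12 ⇐ hydroxyquinone 11 (catalytic enantioselective α-hydroxylation sets the only stereocentre).
4. 11 ⇐ phenacyl acetate 7 + 8 by the same annulation; 6 and 7 both come from 5-bromo-2-hydroxy-3-methoxybenzaldehyde 1.
5. Ring order: both benzene rings are bought in 1; the quinone ring of the future trione half is closed first (step 6) and oxidised to the trione (step 7); the quinone ring of the second half is closed last (step 9).

Key step: step 9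

Remark: the target is taken as drawn (1,4-dione tautomer of the naphthazarin half), with the stereocentre (S) (CIP order O > C3′ > C1′ > ethyl). Unprimed locants refer to the ethyl-naphthoquinone half (C1=O next to C2–Et, C3–O, C4=O), primed locants to the trione half (C2′ stereocentre).

**Step 1**
Reactants: 1 5-bromo-2-hydroxy-3-methoxybenzaldehyde
Product: 2 2-hydroxy-3,5-dimethoxybenzaldehyde
Conditions: NaOMe (5 equiv), CuBr (10 mol %), EtOAc (cat.), MeOH–DMF, 100 °C; aq. HCl
Reagents that add atoms: sodium methoxide, [Na+].[O-]C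
Why: Copper-catalysed Ullmann-type methoxylation of an aryl bromide, as used to convert bromovanillins into syringaldehyde-type ethers, should work because the aldehyde is non-enolisable and the phenoxide tolerates the conditions.

**Step 2**
Reactants: 2 2-hydroxy-3,5-dimethoxybenzaldehyde
Product: 3 2-formyl-4,6-dimethoxyphenyl methyl carbonate
Conditions: ClCO2Me (1.3 equiv), Et3N (1.5 equiv), CH2Cl2, 0 °C
Reagents that add atoms: methyl chloroformate, COC(=O)Cl
Why: Simple O-acylation of the phenol; the methyl carbonate makes the future peri C5 oxygen non-nucleophilic, so it cannot capture the ketocarbenoid intramolecularly in step 8 (benzofuran-3-one formation), and it should survive strong acid and fall in the final BBr3 step.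

**Step 3**
Reactants: 3 2-formyl-4,6-dimethoxyphenyl methyl carbonate
Product: 4 3,5-dimethoxy-2-[(methoxycarbonyl)oxy]benzoic acid
Conditions: NaClO2 (2 equiv), NaH2PO4, 2-methyl-2-butene, t-BuOH–H2O, rt
Reagents that add atoms: sodium chlorite, [Na+].[O-]Cl=O
Why: Pinnick oxidation with a hypochlorite scavenger should convert the aldehyde to the acid without chlorinating the electron-rich ring or touching the carbonate.

**Step 4**
Reactants: 4 3,5-dimethoxy-2-[(methoxycarbonyl)oxy]benzoic acid
Product: 6 2-(2-diazoacetyl)-4,6-dimethoxyphenyl methyl carbonate, via acid chloride 5 (not isolated)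
Conditions: (COCl)2 (1.5 equiv), DMF (cat.), CH2Cl2, 0 °C to rt; evaporate; TMSCHN2 (2.2 equiv), THF–MeCN, 0 °C to rt
Reagents that add atoms: oxalyl chloride, ClC(=O)C(=O)Cl (chlorine of 5); trimethylsilyldiazomethane, C[Si](C)(C)C=[N+]=[N-]
Why: Acid chloride formation followed by C-acylation of trimethylsilyldiazomethane (Arndt–Eistert-type diazoketone synthesis), run cold so that the ortho carbonate stays intact.

**Step 5**
Reactants: 6 2-(2-diazoacetyl)-4,6-dimethoxyphenyl methyl carbonate
Product: 7 2-{3,5-dimethoxy-2-[(methoxycarbonyl)oxy]phenyl}-2-oxoethyl acetate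
Conditions: AcOH (solvent), 60 °C
Reagents that add atoms: acetic acid, CC(=O)O
Why: Protonation of the diazoketone by acetic acid and SN2 displacement of dinitrogen by acetate is the classical route to α-acetoxy ketones.

**Step 6**
Reactants: 7 2-{3,5-dimethoxy-2-[(methoxycarbonyl)oxy]phenyl}-2-oxoethyl acetate; 8 2-oxobutanoic acid
Product: 11 2-ethyl-3-hydroxy-6,8-dimethoxy-5-[(methoxycarbonyl)oxy]naphthalene-1,4-dione, via aroylacrylic acid 9 (not isolated), via enol acetate 10 (not isolated)
Conditions: 8 (3 equiv), P2O5–MeSO3H (1:10 w/w), 25 to 45 °C; then H2O, 50 °C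
Reagents that add atoms: none
Why: Proposed new method: the annulation of step 9 is run first on the simple phenacyl acetate (the enol of 7 adds to the keto carbonyl of 8, dehydration gives the (E)-aroylacrylic acid 9, and its acylium acylates the ring carbon ortho to the ketone, which is para and ortho to the two methoxy groups), the closest known reaction types being the acid-catalysed condensation of aryl ketones with glyoxylic acid and the strong-acid cyclisation of β-aroylacrylic or o-aroylbenzoic acids to quinones, and the labile enol acetate 10 should hydrolyse on the aqueous quench.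

**Step 7**
Reactants: 11 2-ethyl-3-hydroxy-6,8-dimethoxy-5-[(methoxycarbonyl)oxy]naphthalene-1,4-dione
Product: 12 (S)-2-ethyl-2-hydroxy-6,8-dimethoxy-5-[(methoxycarbonyl)oxy]naphthalene-1,3,4(2H)-trione
Conditions: Sc(OTf)3 (10 mol %), chiral pipecolic-acid-derived N,N′-dioxide ligand (11 mol %), 3-phenyl-2-(phenylsulfonyl)oxaziridine (1.3 equiv), 4 Å MS, CH2Cl2, −20 °C
Reagents that add atoms: 3-phenyl-2-(phenylsulfonyl)oxaziridine, O=S(=O)(c1ccccc1)N1OC1c1ccccc1
Why: Catalytic enantioselective α-hydroxylation of a β-dicarbonyl enol by an N-sulfonyloxaziridine under chiral Lewis acid control, in which the scandium complex chelates the C3 enolate oxygen and the C4 carbonyl and the ligand shields one face, so that oxygen should be delivered to C2 from the face on which C3, C1 and the ethyl carbon appear counter-clockwise, which gives (S); the ligand enantiomer is chosen accordingly.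

**Step 8**
Reactants: 12 (S)-2-ethyl-2-hydroxy-6,8-dimethoxy-5-[(methoxycarbonyl)oxy]naphthalene-1,3,4(2H)-trione; 6 2-(2-diazoacetyl)-4,6-dimethoxyphenyl methyl carbonate
Product: 13 (S)-2-(2-{3,5-dimethoxy-2-[(methoxycarbonyl)oxy]phenyl}-2-oxoethoxy)-2-ethyl-6,8-dimethoxy-5-[(methoxycarbonyl)oxy]naphthalene-1,3,4(2H)-trione
Conditions: 6 (2.5 equiv, syringe pump), Rh2(OAc)4 (2 mol %), 4 Å MS, CH2Cl2, 40 °C
Reagents that add atoms: none
Why: Rhodium(II)-carbenoid O–H insertion is a neutral etherification suited to a hindered, base-sensitive tertiary α-ketol (no alkoxide is generated, so no α-ketol or benzilic-type rearrangement), and the stereocentre is untouched because only the O–H bond reacts.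

**Step 9**
Reactants: 13 (S)-2-(2-{3,5-dimethoxy-2-[(methoxycarbonyl)oxy]phenyl}-2-oxoethoxy)-2-ethyl-6,8-dimethoxy-5-[(methoxycarbonyl)oxy]naphthalene-1,3,4(2H)-trione; 8 2-oxobutanoic acid
Product: 15 2-ethyl-3-{[(S)-2-ethyl-6,8-dimethoxy-5-(methoxycarbonyloxy)-1,3,4-trioxo-1,2,3,4-tetrahydronaphthalen-2-yl]oxy}-6,8-dimethoxy-5-(methoxycarbonyloxy)naphthalene-1,4-dione, via aroylacrylic acid 14 (not isolated)
Conditions: 8 (3 equiv), P2O5–MeSO3H (1:10 w/w), 25 to 45 °C; ice–water
Reagents that add atoms: none
Why: Proposed new method: in the dehydrating acid the aryl ketone of 13 enolises toward its only enolisable carbon (the O-bearing methylene C3), the enol adds to the protonated keto carbonyl of 8 and the tertiary aldol loses water to the push–pull alkene 14 (new C2=C3), whose E/Z isomers equilibrate by C-protonation so that the carboxyl can reach the arene; the derived mixed anhydride or acylium then acylates C8a (new C1–C8a), and the 1,2-dicarbonyl oxidation level of 8 delivers the quinone without a redox step. The closest known reaction types are the acid-catalysed condensation of aryl methyl ketones with glyoxylic acid to β-aroylacrylic acids and the cyclodehydration of β-aroylacrylic or o-aroylbenzoic acids to quinones in strong acid; their merger in one pot with a ketone-type α-keto acid is the untested part. The ring closes by intramolecular Friedel–Crafts acylation in a 6-exo-trig mode at the activated acyl carbon. No stereocentre is formed, and the existing (S) centre is quaternary, has no α-hydrogen and cannot ionise between two carbonyl groups, so it is not at risk. Regioselectivity is secured by the tether (only C8a is within reach) and by the C8 (ortho) and C6 (para) methoxy groups, which outweigh the deactivating C4 acyl group, while both carbonyl-substituted aryl rings are too deactivated for intermolecular attack by 8. Chemoselectivity for the keto group of 8 rests on its higher electrophilicity; the internal aldol of the C3 enol onto the C4′ ketone is reversible and cannot dehydrate (bridgehead), and a Nazarov-type closure of C2 onto C8a is disfavoured because C2 carries the electron-withdrawing carboxyl.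

**Step 10**
Reactants: 15 2-ethyl-3-{[(S)-2-ethyl-6,8-dimethoxy-5-(methoxycarbonyloxy)-1,3,4-trioxo-1,2,3,4-tetrahydronaphthalen-2-yl]oxy}-6,8-dimethoxy-5-(methoxycarbonyloxy)naphthalene-1,4-dione
Product: 16 2-ethyl-3-{[(S)-2-ethyl-5,6,8-trihydroxy-1,3,4-trioxo-1,2,3,4-tetrahydronaphthalen-2-yl]oxy}-5,6,8-trihydroxynaphthalene-1,4-dione (target)
Conditions: BBr3 (15 equiv), CH2Cl2, −78 to 0 °C; then H2O, 0 °C
Reagents that add atoms: none
Why: Lewis-acid-assisted SN2 demethylation by bromide should cleave the four aryl methyl ethers and the two methyl carbonates (which lose CO2 on hydrolysis), whereas the tertiary C2′–O ether carbon, flanked by two carbonyl groups, has neither an SN2 nor an SN1 pathway and the quaternary (S) centre cannot epimerise.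

**Compound list**

1 | 5-bromo-2-hydroxy-3-methoxybenzaldehyde | O=Cc1cc(Br)cc(OC)c1O | starting material
2 | 2-hydroxy-3,5-dimethoxybenzaldehyde | O=Cc1cc(OC)cc(OC)c1O | intermediate
3 | 2-formyl-4,6-dimethoxyphenyl methyl carbonate | O=Cc1cc(OC)cc(OC)c1OC(=O)OC | intermediate
4 | 3,5-dimethoxy-2-[(methoxycarbonyl)oxy]benzoic acid | OC(=O)c1cc(OC)cc(OC)c1OC(=O)OC | intermediate
5 | 3,5-dimethoxy-2-[(methoxycarbonyl)oxy]benzoyl chloride | ClC(=O)c1cc(OC)cc(OC)c1OC(=O)OC | intermediate
6 | 2-(2-diazoacetyl)-4,6-dimethoxyphenyl methyl carbonate | [N-]=[N+]=CC(=O)c1cc(OC)cc(OC)c1OC(=O)OC | intermediate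
7 | 2-{3,5-dimethoxy-2-[(methoxycarbonyl)oxy]phenyl}-2-oxoethyl acetate | CC(=O)OCC(=O)c1cc(OC)cc(OC)c1OC(=O)OC | intermediate
8 | 2-oxobutanoic acid | CCC(=O)C(=O)O | starting material
9 | (E)-3-acetoxy-4-{3,5-dimethoxy-2-[(methoxycarbonyl)oxy]phenyl}-2-ethyl-4-oxobut-2-enoic acid | OC(=O)/C(CC)=C(/OC(C)=O)C(=O)c1cc(OC)cc(OC)c1OC(=O)OC | intermediate
10 | 3-acetoxy-2-ethyl-6,8-dimethoxy-5-[(methoxycarbonyl)oxy]naphthalene-1,4-dione | CCC1=C(OC(C)=O)C(=O)c2c(OC(=O)OC)c(OC)cc(OC)c2C1=O | intermediate
11 | 2-ethyl-3-hydroxy-6,8-dimethoxy-5-[(methoxycarbonyl)oxy]naphthalene-1,4-dione | CCC1=C(O)C(=O)c2c(OC(=O)OC)c(OC)cc(OC)c2C1=O | intermediate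
12 | (S)-2-ethyl-2-hydroxy-6,8-dimethoxy-5-[(methoxycarbonyl)oxy]naphthalene-1,3,4(2H)-trione | O[C@]1(CC)C(=O)C(=O)c2c(OC(=O)OC)c(OC)cc(OC)c2C1=O | intermediate
13 | (S)-2-(2-{3,5-dimethoxy-2-[(methoxycarbonyl)oxy]phenyl}-2-oxoethoxy)-2-ethyl-6,8-dimethoxy-5-[(methoxycarbonyl)oxy]naphthalene-1,3,4(2H)-trione | O=C(CO[C@]1(CC)C(=O)C(=O)c2c(OC(=O)OC)c(OC)cc(OC)c2C1=O)c1cc(OC)cc(OC)c1OC(=O)OC | intermediate
14 | (E)-4-{3,5-dimethoxy-2-[(methoxycarbonyl)oxy]phenyl}-2-ethyl-3-{[(S)-2-ethyl-6,8-dimethoxy-5-(methoxycarbonyloxy)-1,3,4-trioxo-1,2,3,4-tetrahydronaphthalen-2-yl]oxy}-4-oxobut-2-enoic acid | OC(=O)/C(CC)=C(/O[C@]1(CC)C(=O)C(=O)c2c(OC(=O)OC)c(OC)cc(OC)c2C1=O)C(=O)c1cc(OC)cc(OC)c1OC(=O)OC | intermediate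
15 | 2-ethyl-3-{[(S)-2-ethyl-6,8-dimethoxy-5-(methoxycarbonyloxy)-1,3,4-trioxo-1,2,3,4-tetrahydronaphthalen-2-yl]oxy}-6,8-dimethoxy-5-(methoxycarbonyloxy)naphthalene-1,4-dione | CCC1=C(O[C@]2(CC)C(=O)C(=O)c3c(OC(=O)OC)c(OC)cc(OC)c3C2=O)C(=O)c2c(OC(=O)OC)c(OC)cc(OC)c2C1=O | intermediate
16 | 2-ethyl-3-{[(S)-2-ethyl-5,6,8-trihydroxy-1,3,4-trioxo-1,2,3,4-tetrahydronaphthalen-2-yl]oxy}-5,6,8-trihydroxynaphthalene-1,4-dione | CCC1=C(O[C@]2(CC)C(=O)C(=O)c3c(O)c(O)cc(O)c3C2=O)C(=O)c2c(O)c(O)cc(O)c2C1=O | target

**Step count and risks**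

Total steps: 10. Longest linear sequence: 10 (1 → 2 → 3 → 4 → 6 → 7 → 11 → 12 → 13 → 15 → 16; diazoketone 6 is used in steps 5 and 8).

Steps most likely to fail:

1. Step 9 (Proposed new method). The intermolecular acid-catalysed aldol addition of the enol of 13 to 8 may be slower than self-condensation or decarbonylation of 8. Once 14 has formed, its enol ether may be cleaved by the water released, or a Nazarov-type closure may compete with the acylation. Fallback (known chemistry), from 13 back to 15: 13 is converted with TMSOTf/Et3N (CH2Cl2, −78 to 0 °C) into the trimethylsilyl enol ether F1. F1 undergoes a TiCl4-mediated Mukaiyama aldol addition to ethyl 2-oxobutanoate (CH2Cl2, −78 °C) to give the tertiary aldol ester F2. F2 is then dehydrated and cycloacylated in P2O5–MeSO3H, the ester acting as acyl donor, to rejoin the route at 15.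

2. Step 6 (Proposed new method). The same untested cascade; in addition the α-acetoxy ketone may cyclise to a 1,3-dioxolium ion or lose its acetyl group, which would stall the aldol stage. Fallback (known chemistry), from 7 back to 11: acid-catalysed condensation of 7 with glyoxylic acid (AcOH, cat. H2SO4, 95 °C) gives the aroylacrylic acid F3. Cyclodehydration of F3 in concentrated H2SO4, with hydrolysis of the enol acetate on aqueous quench, gives the hydroxyquinone F4. Silver/persulfate decarboxylative radical ethylation of F4 with propanoic acid (AgNO3, (NH4)2S2O8, MeCN–H2O, 65 °C) at the free quinone carbon gives 11.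

3. Step 8. Insertion into the hindered, electron-poor tertiary hydroxyl may be outrun by carbene dimerisation and by carbonyl-ylide formation at the vicinal dione of 12. Fallback, from 6 and 12 back to 13: 6 is converted with aqueous HBr (Et2O, 0 °C) into the bromoketone F5. 12 is then alkylated with F5 under halide abstraction (AgOTf, 2,6-di-tert-butyl-4-methylpyridine, CH2Cl2, 0 °C to rt) to give 13.

**Further compounds**

F1 | step 9 | trimethylsilyl enol ether of 13 (enol geometry not fixed) | C[Si](C)(C)OC(=CO[C@]1(CC)C(=O)C(=O)c2c(OC(=O)OC)c(OC)cc(OC)c2C1=O)c1cc(OC)cc(OC)c1OC(=O)OC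
F2 | step 9 | ethyl 4-{3,5-dimethoxy-2-[(methoxycarbonyl)oxy]phenyl}-2-ethyl-2-hydroxy-3-{[(S)-2-ethyl-6,8-dimethoxy-5-(methoxycarbonyloxy)-1,3,4-trioxo-1,2,3,4-tetrahydronaphthalen-2-yl]oxy}-4-oxobutanoate (mixture at the two new centres) | CCOC(=O)C(O)(CC)C(O[C@]1(CC)C(=O)C(=O)c2c(OC(=O)OC)c(OC)cc(OC)c2C1=O)C(=O)c1cc(OC)cc(OC)c1OC(=O)OC
F3 | step 6 | (E)-3-acetoxy-4-{3,5-dimethoxy-2-[(methoxycarbonyl)oxy]phenyl}-4-oxobut-2-enoic acid | OC(=O)/C=C(/OC(C)=O)C(=O)c1cc(OC)cc(OC)c1OC(=O)OC
F4 | step 6 | 2-hydroxy-5,7-dimethoxy-8-[(methoxycarbonyl)oxy]naphthalene-1,4-dione | OC1=CC(=O)c2c(OC)cc(OC)c(OC(=O)OC)c2C1=O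
F5 | step 8 | 2-(2-bromoacetyl)-4,6-dimethoxyphenyl methyl carbonate | BrCC(=O)c1cc(OC)cc(OC)c1OC(=O)OC
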